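**Retrosynthetic overview**

1. Numbering: lactone O1–C5, side chain C6–C18 outward from C5, furan on C18. The strategy rests on C11, a methyl-bearing sp3 carbon between the C10 methylene and the conjugated (12E,14E)-diene C12–C15, that is, the end carbon of a methyl-terminated pentadienyl unit.
2. Last disconnection: the tetronic acid ring (O1–C5), the only ring made in the route (the furan is bought), is opened at C3–C4 (Dieckmann) to an O-propanoyl α-hydroxy methyl ester. The propanoyl group is placed on the C5 oxygen before the coupling, where it is a spectator, so that only the ring closure follows.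
3. Key disconnection: C10–C11, by nickel/pybox enantioconvergent Negishi coupling of the racemic C11 dienyl chloride (C11–C18 plus furan) with a C4–C10 homoallylic alkylzinc bromide that already carries C5 (R).
4. Chloride: 3-bromofuran plus oxetane (C16–C18), syn-carbocupration of ethyl but-2-ynoate (C13–C15, 14E), ketophosphonate olefination (C11–C12, 12E), Luche reduction, chlorination.
5. Zinc reagent: pent-3-yn-1-ol by hydrozirconation–iodination (7E alkene), copper-catalysed opening of methyl (R)-glycidate (C4–C6, C5 from the chiral pool), propanoylation, bromination, zinc insertion.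

Key step: step 16

Assumption: the (R,R)-enantiomer of the phenethyl-pybox ligand is taken to deliver the S configuration at C11; if a model coupling shows the opposite sense, the (S,S)-ligand is used and nothing else changes.

**Route**

Step 1
Reactants: 1 3-bromofuran; 2 oxetane
Product: 4 3-(furan-3-yl)propan-1-ol, via furan-3-yllithium 3 (not isolated)
Conditions: n-BuLi, THF, −78 °C; then oxetane, BF3·OEt2, −78 °C
Reagents that add atoms: none
Why: Bromine–lithium exchange gives furan-3-yllithium, which keeps its position at −78 °C, and the BF3-activated oxetane is opened by the organolithium (Lewis-acid-promoted opening of a cyclic ether) to install the C16–C18 tether in one operation.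

Step 2
Reactants: 4 3-(furan-3-yl)propan-1-ol
Product: 5 3-(3-bromopropyl)furan
Conditions: CBr4, PPh3, CH2Cl2, 0 °C
Reagents that add atoms: carbon tetrabromide, BrC(Br)(Br)Br
Why: Appel bromination of a primary alcohol under neutral conditions that the furan tolerates.

Step 3
Reactants: 5 3-(3-bromopropyl)furan; 6 ethyl but-2-ynoate
Product: 9 ethyl (2E)-6-(furan-3-yl)-3-methylhex-2-enoate, via Grignard reagent 7 (not isolated), via alkylcopper 8 (not isolated)
Conditions: Mg, THF, rt; CuBr·SMe2 (1 equiv), THF, −45 °C; ethyl but-2-ynoate, −78 °C; NH4Cl quench at −78 °C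
Reagents that add atoms: none
Why: The alkylcopper adds syn across the ynoate at −78 °C (carbocupration / conjugate addition) and low-temperature protonation of the alkenylcopper with retention fixes the 14E trisubstituted alkene, the new chain trans to the ester.

Step 4
Reactants: 9 ethyl (2E)-6-(furan-3-yl)-3-methylhex-2-enoate
Product: 10 (2E)-6-(furan-3-yl)-3-methylhex-2-en-1-ol
Conditions: i-Bu2AlH (2.3 equiv), CH2Cl2, −78 to 0 °C
Reagents that add atoms: none
Why: i-Bu2AlH reduces the conjugated ester in the 1,2-sense to the allylic alcohol without affecting the alkene geometry or the furan.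

Step 5
Reactants: 10 (2E)-6-(furan-3-yl)-3-methylhex-2-en-1-ol
Product: 11 (2E)-6-(furan-3-yl)-3-methylhex-2-enal
Conditions: MnO2, CH2Cl2, rt
Reagents that add atoms: none
Why: MnO2 oxidises allylic alcohols selectively to enals under neutral conditions with retention of the E geometry.

Step 6
Reactants: 11 (2E)-6-(furan-3-yl)-3-methylhex-2-enal
Product: 12 (3E,5E)-9-(furan-3-yl)-6-methylnona-3,5-dien-2-one
Conditions: dimethyl (2-oxopropyl)phosphonate, LiCl, i-Pr2NEt, MeCN, rt
Reagents that add atoms: dimethyl (2-oxopropyl)phosphonate, COP(=O)(OC)CC(C)=O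
Why: Horner–Wadsworth–Emmons olefination with a β-ketophosphonate under mild LiCl/amine conditions should give the E enone (C12=C13) without base-induced isomerisation of the enal.

Step 7
Reactants: 12 (3E,5E)-9-(furan-3-yl)-6-methylnona-3,5-dien-2-one
Product: 13 racemic (3E,5E)-9-(furan-3-yl)-6-methylnona-3,5-dien-2-ol
Conditions: NaBH4, CeCl3·7H2O, MeOH, 0 °C
Reagents that add atoms: none
Why: Luche reduction delivers hydride 1,2 to the dienone carbonyl; the carbinol centre needs no control because its configuration is erased in step 16.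

Step 8
Reactants: 13 racemic (3E,5E)-9-(furan-3-yl)-6-methylnona-3,5-dien-2-ol
Product: 15 racemic 3-[(4E,6E)-8-chloro-4-methylnona-4,6-dien-1-yl]furan, via dienyl mesylate 14 (not isolated)
Conditions: MsCl, LiCl, 2,4,6-collidine, DMF, 0 °C; pentane extraction, used at once without chromatography
Reagents that add atoms: lithium chloride, [Li+].[Cl-]; methanesulfonyl chloride, CS(=O)(=O)Cl (sulfonyl group in 14 only, its chloride may also end up in 15)
Why: Mesylation in the presence of chloride converts an allylic-type alcohol into the chloride under buffered, non-acidic conditions (sulfonate displacement by chloride); allyl-transposed isomers that may accompany the product converge in step 16.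

Step 9
Reactants: 16 pent-3-yn-1-ol
Product: 17 tert-butyldimethyl(pent-3-yn-1-yloxy)silane
Conditions: TBSCl, imidazole, CH2Cl2, rt
Reagents that add atoms: tert-butyldimethylsilyl chloride, CC(C)(C)[Si](C)(C)Cl
Why: Standard silylation protects the primary alcohol against the organometallic steps that follow.

Step 10
Reactants: 17 tert-butyldimethyl(pent-3-yn-1-yloxy)silane
Product: 19 tert-butyl{[(3E)-4-iodopent-3-en-1-yl]oxy}dimethylsilane, via alkenylzirconocene chloride 18 (not isolated)
Conditions: Cp2Zr(H)Cl (2 equiv), THF, 50 °C; then I2, 0 °C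
Reagents that add atoms: iodine, II
Why: Syn hydrozirconation of the internal alkyne with excess Cp2Zr(H)Cl under equilibrating conditions places zirconium on the less hindered, methyl-bearing carbon, and iodinolysis with retention gives the E alkenyl iodide that becomes the 7E alkene.

Step 11
Reactants: 19 tert-butyl{[(3E)-4-iodopent-3-en-1-yl]oxy}dimethylsilane; 20 methyl (2R)-oxirane-2-carboxylate
Product: 23 methyl (2R,4E)-7-(tert-butyldimethylsilyloxy)-2-hydroxy-4-methylhept-4-enoate, via alkenyllithium 21 (not isolated), via alkenylmagnesium bromide 22 (not isolated)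
Conditions: t-BuLi (2 equiv), Et2O, −78 °C; MgBr2·OEt2, −78 to 0 °C; CuI (15 mol %), THF, then 20, −40 °C; NH4Cl quench
Reagents that add atoms: none
Why: Iodine–lithium exchange with retention of alkene geometry, transmetalation to magnesium and copper-catalysed epoxide opening at the unsubstituted CH2 of the glycidate form C6–C7; C5 (R) comes unchanged from the glycidate because its C–O bond is not touched.

Step 12
Reactants: 23 methyl (2R,4E)-7-(tert-butyldimethylsilyloxy)-2-hydroxy-4-methylhept-4-enoate
Product: 24 methyl (2R,4E)-7-(tert-butyldimethylsilyloxy)-4-methyl-2-(propanoyloxy)hept-4-enoate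
Conditions: EtCOCl, pyridine, DMAP (cat.), CH2Cl2, 0 °C
Reagents that add atoms: propanoyl chloride, CCC(Cl)=O
Why: Acylation of the secondary alcohol under pyridine/DMAP installs the future C2–C3 unit of the tetronic acid as an ester that also masks the C5 oxygen during the coupling.

Step 13
Reactants: 24 methyl (2R,4E)-7-(tert-butyldimethylsilyloxy)-4-methyl-2-(propanoyloxy)hept-4-enoate
Product: 25 methyl (2R,4E)-7-hydroxy-4-methyl-2-(propanoyloxy)hept-4-enoate
Conditions: HF·pyridine, pyridine, THF, 0 °C to rt
Reagents that add atoms: none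
Why: Buffered fluoride cleaves the primary silyl ether and leaves both esters, the alkene and the C5 stereocentre untouched.

Step 14
Reactants: 25 methyl (2R,4E)-7-hydroxy-4-methyl-2-(propanoyloxy)hept-4-enoate
Product: 26 methyl (2R,4E)-7-bromo-4-methyl-2-(propanoyloxy)hept-4-enoate
Conditions: CBr4, PPh3, CH2Cl2, 0 °C
Reagents that add atoms: carbon tetrabromide, BrC(Br)(Br)Br
Why: Appel bromination of the primary homoallylic alcohol under neutral conditions compatible with the two esters.

Step 15
Reactants: 26 methyl (2R,4E)-7-bromo-4-methyl-2-(propanoyloxy)hept-4-enoate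
Product: 27 {(3E,6R)-7-methoxy-4-methyl-7-oxo-6-(propanoyloxy)hept-3-en-1-yl}zinc bromide (titrated DMA solution, used directly)
Conditions: Zn dust (1.5 equiv), I2 (5 mol %), DMA, 70 °C
Reagents that add atoms: zinc, [Zn]
Why: Direct insertion of iodine-activated zinc dust into a primary alkyl bromide in a polar amide solvent gives the alkylzinc bromide, a reagent class that tolerates esters.

Step 16
Reactants: 15 racemic 3-[(4E,6E)-8-chloro-4-methylnona-4,6-dien-1-yl]furan; 27 {(3E,6R)-7-methoxy-4-methyl-7-oxo-6-(propanoyloxy)hept-3-en-1-yl}zinc bromide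
Product: 28 methyl (2R,4E,8S,9E,11E)-15-(furan-3-yl)-4,8,12-trimethyl-2-(propanoyloxy)pentadeca-4,9,11-trienoate
Conditions: NiCl2·glyme (5 mol %), 2,6-bis[(4R)-4-(2-phenylethyl)-4,5-dihydrooxazol-2-yl]pyridine (5.5 mol %), NaCl (4 equiv), 27 (1.3 equiv), DMA/DMF 1:1, −10 °C
Reagents that add atoms: none
Why: Proposed new method: a monovalent nickel–pybox species abstracts chloride from either enantiomer of 15, and from any allyl-transposed isomer, to give one pentadienyl radical delocalised over C11, C13 and C15, which is captured by the pybox-bound alkylnickel formed by transmetalation from 27, and reductive elimination from the resulting trivalent nickel forms C10–C11; the closest known reaction is the nickel/pybox enantioconvergent Negishi coupling of racemic secondary allylic chlorides with alkylzinc halides, extended here by one vinylogous unit. No ring is closed in this step. The new stereocentre C11 (8S in the product numbering) is set by the chiral ligand alone, because the configuration of the chloride is lost in the radical and the C5 stereocentre of 27 lies five bonds from the reacting carbon. The step needs bond formation at C11 and not at C13 or C15: attack at C11 keeps the C12–C15 diene conjugated and gives a secondary centre, whereas C13 would break the conjugation and C15 would create a quaternary carbon, the same preferences (conjugation kept, less hindered terminus) that rule the known unsymmetrical allylic cases. The 12E geometry is expected from the extended geometry of the delocalised intermediate, and the esters, furan and trisubstituted alkene are inert to an alkylzinc halide at −10 °C.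

Step 17
Reactants: 28 methyl (2R,4E,8S,9E,11E)-15-(furan-3-yl)-4,8,12-trimethyl-2-(propanoyloxy)pentadeca-4,9,11-trienoate
Product: 29 (5R)-5-[(2E,6S,7E,9E)-13-(furan-3-yl)-2,6,10-trimethyltrideca-2,7,9-trien-1-yl]-4-hydroxy-3-methylfuran-2(5H)-one (CNP0129957.3)
Conditions: LiN(SiMe3)2 (2.5 equiv), THF, −78 to 0 °C; then 1 M HCl, 0 °C
Reagents that add atoms: none
Why: Dieckmann cyclisation, in which the lithium enolate of the propanoate attacks the neighbouring methyl ester (5-exo-trig) with loss of methoxide and the product is held as its tetronate anion, which shields C5 from deprotonation, so that acidification should give the 4-hydroxybutenolide with C5 (R) carried over from the glycidate.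

**Compound list**

1 | 3-bromofuran | Brc1ccoc1 | starting material
2 | oxetane | C1COC1 | starting material
3 | furan-3-yllithium | [Li]c1ccoc1 | intermediate
4 | 3-(furan-3-yl)propan-1-ol | OCCCc1ccoc1 | intermediate
5 | 3-(3-bromopropyl)furan | BrCCCc1ccoc1 | intermediate
6 | ethyl but-2-ynoate | CCOC(=O)C#CC | starting material
7 | [3-(furan-3-yl)propyl]magnesium bromide | Br[Mg]CCCc1ccoc1 | intermediate
8 | [3-(furan-3-yl)propyl]copper (as its MgBr2 complex) | [Cu]CCCc1ccoc1 | intermediate
9 | ethyl (2E)-6-(furan-3-yl)-3-methylhex-2-enoate | CCOC(=O)/C=C(\C)CCCc1ccoc1 | intermediate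
10 | (2E)-6-(furan-3-yl)-3-methylhex-2-en-1-ol | OC/C=C(\C)CCCc1ccoc1 | intermediate
11 | (2E)-6-(furan-3-yl)-3-methylhex-2-enal | O=C/C=C(\C)CCCc1ccoc1 | intermediate
12 | (3E,5E)-9-(furan-3-yl)-6-methylnona-3,5-dien-2-one | CC(=O)/C=C/C=C(\C)CCCc1ccoc1 | intermediate
13 | racemic (3E,5E)-9-(furan-3-yl)-6-methylnona-3,5-dien-2-ol | CC(O)/C=C/C=C(\C)CCCc1ccoc1 | intermediate
14 | racemic (3E,5E)-9-(furan-3-yl)-6-methylnona-3,5-dien-2-yl methanesulfonate | CC(OS(C)(=O)=O)/C=C/C=C(\C)CCCc1ccoc1 | intermediate
15 | racemic 3-[(4E,6E)-8-chloro-4-methylnona-4,6-dien-1-yl]furan | CC(Cl)/C=C/C=C(\C)CCCc1ccoc1 | intermediate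
16 | pent-3-yn-1-ol | CC#CCCO | starting material
17 | tert-butyldimethyl(pent-3-yn-1-yloxy)silane | CC#CCCO[Si](C)(C)C(C)(C)C | intermediate
18 | chlorobis(cyclopentadienyl)[(2E)-5-(tert-butyldimethylsilyloxy)pent-2-en-2-yl]zirconium | Cl[Zr](C1C=CC=C1)(C1C=CC=C1)/C(C)=C/CCO[Si](C)(C)C(C)(C)C | intermediate
19 | tert-butyl{[(3E)-4-iodopent-3-en-1-yl]oxy}dimethylsilane | I/C(C)=C/CCO[Si](C)(C)C(C)(C)C | intermediate
20 | methyl (2R)-oxirane-2-carboxylate | COC(=O)[C@H]1CO1 | starting material
21 | [(2Z)-5-(tert-butyldimethylsilyloxy)pent-2-en-2-yl]lithium (geometry of 19 retained; descriptor changes because lithium ranks below carbon) | [Li]/C(C)=C/CCO[Si](C)(C)C(C)(C)C | intermediate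
22 | [(2E)-5-(tert-butyldimethylsilyloxy)pent-2-en-2-yl]magnesium bromide | Br[Mg]/C(C)=C/CCO[Si](C)(C)C(C)(C)C | intermediate
23 | methyl (2R,4E)-7-(tert-butyldimethylsilyloxy)-2-hydroxy-4-methylhept-4-enoate | COC(=O)[C@H](O)C/C(C)=C/CCO[Si](C)(C)C(C)(C)C | intermediate
24 | methyl (2R,4E)-7-(tert-butyldimethylsilyloxy)-4-methyl-2-(propanoyloxy)hept-4-enoate | COC(=O)[C@H](OC(=O)CC)C/C(C)=C/CCO[Si](C)(C)C(C)(C)C | intermediate
25 | methyl (2R,4E)-7-hydroxy-4-methyl-2-(propanoyloxy)hept-4-enoate | COC(=O)[C@H](OC(=O)CC)C/C(C)=C/CCO | intermediate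
26 | methyl (2R,4E)-7-bromo-4-methyl-2-(propanoyloxy)hept-4-enoate | COC(=O)[C@H](OC(=O)CC)C/C(C)=C/CCBr | intermediate
27 | {(3E,6R)-7-methoxy-4-methyl-7-oxo-6-(propanoyloxy)hept-3-en-1-yl}zinc bromide | Br[Zn]CC/C=C(\C)C[C@@H](OC(=O)CC)C(=O)OC | intermediate
28 | methyl (2R,4E,8S,9E,11E)-15-(furan-3-yl)-4,8,12-trimethyl-2-(propanoyloxy)pentadeca-4,9,11-trienoate | COC(=O)[C@H](OC(=O)CC)C/C(C)=C/CC[C@H](C)/C=C/C=C(\C)CCCc1ccoc1 | intermediate
29 | (5R)-5-[(2E,6S,7E,9E)-13-(furan-3-yl)-2,6,10-trimethyltrideca-2,7,9-trien-1-yl]-4-hydroxy-3-methylfuran-2(5H)-one | CC1=C(O)[C@@H](C/C(C)=C/CC[C@H](C)/C=C/C=C(\C)CCCc2ccoc2)OC1=O | target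

**Step count**

Total: 17 steps. Longest linear sequence: 10 steps (steps 1–8, 16, 17, from 3-bromofuran); the other branch is 9 steps (steps 9–15, 16, 17).

**Steps most likely to fail**

Step 16 (proposed new method). What may go wrong: bond formation at C13 or C15 instead of C11, low enantioselectivity on the vinylogous allyl system, rotation about C14–C15 in the delocalised intermediate with loss of the 14E geometry, or ionisation and elimination of the labile chloride before it is consumed. The fallback sets out from 27 and 10 and comes back at 28. It sets C11 by the known nickel/pybox enantioconvergent Negishi coupling of racemic α-bromo amides and then builds the diene by olefination. Racemic N-benzyl-2-bromo-N-phenylpropanamide F1 (from 2-bromopropanoyl bromide and N-benzylaniline, Et3N, CH2Cl2) is coupled with 27 (NiCl2·glyme, the appropriate enantiomer of i-Pr-pybox, DMI/THF, 0 °C) to give methyl (2R,4E,8S)-9-[benzyl(phenyl)amino]-4,8-dimethyl-9-oxo-2-(propanoyloxy)non-4-enoate F2. Cp2Zr(H)Cl in THF at rt should reduce the tertiary amide, leaving both esters, to methyl (2R,4E,8S)-4,8-dimethyl-9-oxo-2-(propanoyloxy)non-4-enoate F3. In parallel, alcohol 10 is converted with CBr4/PPh3 into 3-[(4E)-6-bromo-4-methylhex-4-en-1-yl]furan F4 and by Arbuzov reaction with P(OEt)3 into diethyl [(2E)-6-(furan-3-yl)-3-methylhex-2-en-1-yl]phosphonate F5. The lithium anion of F5 (LiN(SiMe3)2, THF, −78 °C) and F3 should give 28 by Horner–Wadsworth–Emmons olefination, with the new C12=C13 bond expected to be mainly E.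

Step 17. What may go wrong: deprotonation at C5 (alpha to the methyl ester and bearing the acyloxy group) competes with enolisation of the propanoate, which erodes the C5 configuration or leads to a 1,2-acyl shift instead of ring closure. The fallback sets out from 28 and comes back at 29. It makes the C3–C4 bond intermolecularly on a silyl-protected α-oxy ester and closes the ring by lactonisation. Methanolysis of the propanoate (K2CO3, MeOH, 0 °C) gives methyl (2R,4E,8S,9E,11E)-15-(furan-3-yl)-2-hydroxy-4,8,12-trimethylpentadeca-4,9,11-trienoate F6. Silylation (TBSOTf, 2,6-lutidine, CH2Cl2, −78 °C) gives methyl (2R,4E,8S,9E,11E)-2-(tert-butyldimethylsilyloxy)-15-(furan-3-yl)-4,8,12-trimethylpentadeca-4,9,11-trienoate F7. Crossed Claisen condensation with the lithium enolate of ethyl propanoate (LiN(i-Pr)2, THF, −78 to −20 °C) gives ethyl (4R,6E,10S,11E,13E)-4-(tert-butyldimethylsilyloxy)-17-(furan-3-yl)-2,6,10,14-tetramethyl-3-oxoheptadeca-6,11,13-trienoate F8 as a mixture at C2. Bu4NF in THF then removes the silyl group, and the freed alkoxide should lactonise onto the ethyl ester to give 29 after mild acidification.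

Step 11. What may go wrong: 1,2-addition of the alkenylmagnesium reagent to the methyl ester of the glycidate in competition with the copper-catalysed epoxide opening, or protonation of the alkenyl metal. The fallback sets out from 19 and comes back at 23. It replaces the ester by an alcohol during C–C bond formation and oxidises afterwards. Alkenylmagnesium bromide 22, made as in step 11, opens (S)-glycidol (deprotonated beforehand with n-BuLi; CuI cat., THF, −30 °C) to give (2R,4E)-7-(tert-butyldimethylsilyloxy)-4-methylhept-4-ene-1,2-diol F9. Selective oxidation of the primary alcohol (TEMPO, PhI(OAc)2, MeCN/H2O) gives (2R,4E)-7-(tert-butyldimethylsilyloxy)-2-hydroxy-4-methylhept-4-enoic acid F10, and Me3SiCHN2 in MeOH/toluene gives 23.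

**Further compounds**

F1 | step 16 | racemic N-benzyl-2-bromo-N-phenylpropanamide | CC(Br)C(=O)N(Cc1ccccc1)c1ccccc1
F2 | step 16 | methyl (2R,4E,8S)-9-[benzyl(phenyl)amino]-4,8-dimethyl-9-oxo-2-(propanoyloxy)non-4-enoate | COC(=O)[C@H](OC(=O)CC)C/C(C)=C/CC[C@H](C)C(=O)N(Cc1ccccc1)c1ccccc1
F3 | step 16 | methyl (2R,4E,8S)-4,8-dimethyl-9-oxo-2-(propanoyloxy)non-4-enoate | COC(=O)[C@H](OC(=O)CC)C/C(C)=C/CC[C@H](C)C=O
F4 | step 16 | 3-[(4E)-6-bromo-4-methylhex-4-en-1-yl]furan | BrC/C=C(\C)CCCc1ccoc1
F5 | step 16 | diethyl [(2E)-6-(furan-3-yl)-3-methylhex-2-en-1-yl]phosphonate | CCOP(=O)(OCC)C/C=C(\C)CCCc1ccoc1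
F6 | step 17 | methyl (2R,4E,8S,9E,11E)-15-(furan-3-yl)-2-hydroxy-4,8,12-trimethylpentadeca-4,9,11-trienoate | COC(=O)[C@H](O)C/C(C)=C/CC[C@H](C)/C=C/C=C(\C)CCCc1ccoc1
F7 | step 17 | methyl (2R,4E,8S,9E,11E)-2-(tert-butyldimethylsilyloxy)-15-(furan-3-yl)-4,8,12-trimethylpentadeca-4,9,11-trienoate | COC(=O)[C@H](O[Si](C)(C)C(C)(C)C)C/C(C)=C/CC[C@H](C)/C=C/C=C(\C)CCCc1ccoc1
F8 | step 17 | ethyl (4R,6E,10S,11E,13E)-4-(tert-butyldimethylsilyloxy)-17-(furan-3-yl)-2,6,10,14-tetramethyl-3-oxoheptadeca-6,11,13-trienoate | CCOC(=O)C(C)C(=O)[C@H](O[Si](C)(C)C(C)(C)C)C/C(C)=C/CC[C@H](C)/C=C/C=C(\C)CCCc1ccoc1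
F9 | step 11 | (2R,4E)-7-(tert-butyldimethylsilyloxy)-4-methylhept-4-ene-1,2-diol | OC[C@H](O)C/C(C)=C/CCO[Si](C)(C)C(C)(C)C
F10 | step 11 | (2R,4E)-7-(tert-butyldimethylsilyloxy)-2-hydroxy-4-methylhept-4-enoic acid | OC(=O)[C@H](O)C/C(C)=C/CCO[Si](C)(C)C(C)(C)C
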